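**Plan**

1. Positions follow germacrane numbering (ring C1–C10; lactone O–C6, C7, C11=C13, C12=O). The α-methylene-γ-lactone is a trans C6-hydroxy/C7-ethynyl pair plus one carbon (C12), so after removal of the two silyl ethers the retrosynthesis cuts O–C12 and C11–C12 and excises CO.
2. Further cuts: the C9 ester C–O bond, ring bond C9–C10 (alkenyl iodide/aldehyde), the C1=C10 olefin (iodo-ylide), C6–C7 (enal/propargylic mesylate) and C2–C3 (glycolate alkylation).
3. Forward: the chain is joined in the order C2–C3, C6–C7, C1=C10; the ten-membered ring closes at C9–C10; the side-chain acid is esterified; the lactone ring closes last by CO insertion; desilylation ends the route.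
4. Stereochemistry: C2 from an (S)-benzyloxazolidinone glycolate alkylation; C7 from an (R)-propargylic mesylate (asymmetric transfer hydrogenation) with net inversion, C6 from the anti-selective allenylindium addition; C9 in the ring closure.
5. Olefin geometry: 4E from SeO2 oxidation of prenyl acetate, 1(10)Z from the iodo-ylide olefination, side-chain Z from (Z)-2-iodobut-2-enal.

Key step: step 26

Remark: compounds 4 and 12 are taken as purchasable; TBS = tert-butyldimethylsilyl, TES = triethylsilyl, TMS = trimethylsilyl, PMB = 4-methoxybenzyl.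

**Route**

Step 1
Reactants: 1 prenyl acetate
Product: 2 (E)-4-hydroxy-3-methylbut-2-en-1-yl acetate
Conditions: SeO2 (cat.), t-BuOOH, salicylic acid (cat.), CH2Cl2, rt
Reagents that add atoms: tert-butyl hydroperoxide, CC(C)(C)OO (oxygen source, relayed by SeO2, O=[Se]=O)
Why: Selenium dioxide allylic oxidation (ene reaction, then [2,3]-sigmatropic shift) attacks the methyl group trans to the acetoxymethyl chain, which should give the E allylic alcohol that becomes the C4=C5 olefin with C3 oxygenated.

Step 2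
Reactants: 2 (E)-4-hydroxy-3-methylbut-2-en-1-yl acetate
Product: 3 (E)-4-iodo-3-methylbut-2-en-1-yl acetate
Conditions: PPh3, I2, imidazole, CH2Cl2, 0 °C, dark
Reagents that add atoms: iodine, II
Why: Appel-type iodination displaces the oxyphosphonium of the primary allylic alcohol by SN2, leaving the acetate and the alkene geometry untouched if the iodide is kept cold and used at once.

Step 3
Reactants: 4 2-[(tert-butyldimethylsilyl)oxy]acetic acid; 5 (S)-4-benzyloxazolidin-2-one
Product: 7 (S)-4-benzyl-3-{2-[(tert-butyldimethylsilyl)oxy]acetyl}oxazolidin-2-one, via mixed pivalic anhydride 6 (not isolated)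
Conditions: t-BuCOCl, Et3N, THF, −20 °C; then 5, LiCl, −20 °C → rt
Reagents that add atoms: none
Why: N-Acylation of the oxazolidinone through the mixed pivalic anhydride under LiCl/Et3N activation is a standard entry to such imides and spares the silyl ether.

Step 4
Reactants: 7 glycolyl imide; 3 allylic iodide
Product: 9 (S)-4-benzyl-3-[(2R,4E)-6-acetoxy-2-(tert-butyldimethylsilyloxy)-4-methylhex-4-enoyl]oxazolidin-2-one, via sodium enolate 8 (not isolated)
Conditions: NaN(SiMe3)2, THF, −78 °C; then 3, −78 → −45 °C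
Reagents that add atoms: none
Why: Evans-type glycolate alkylation, in which the chelated sodium Z-enolate is shielded on one face by the benzyl group, so the allylic iodide should add to the opposite face, forming C2–C3 and setting C2 as R.

Step 5
Reactants: 9 alkylated imide
Product: 10 methyl (2R,4E)-2-(tert-butyldimethylsilyloxy)-6-hydroxy-4-methylhex-4-enoate
Conditions: K2CO3, MeOH, 0 °C
Reagents that add atoms: methanol, CO
Why: Carbonate-catalysed methanolysis cleaves the exocyclic imide carbonyl (activated by the α-oxygen) and transesterifies the acetate in one operation, and C2 is not expected to epimerise at 0 °C.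

Step 6
Reactants: 10 hydroxy ester
Product: 11 methyl (2R,4E)-2-(tert-butyldimethylsilyloxy)-4-methyl-6-oxohex-4-enoate
Conditions: MnO2, CH2Cl2, rt
Reagents that add atoms: none
Why: MnO2 oxidises only the allylic alcohol under neutral conditions, giving the E enal that serves as the C6 electrophile.

Step 7
Reactants: 12 3-[(4-methoxybenzyl)oxy]propan-1-ol
Product: 13 3-[(4-methoxybenzyl)oxy]propanal
Conditions: TEMPO (cat.), PhI(OAc)2, CH2Cl2, rt
Reagents that add atoms: none
Why: Oxoammonium (TEMPO) oxidation stops at the aldehyde and tolerates the PMB ether.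

Step 8
Reactants: 14 trimethylsilylacetylene; 13 3-[(4-methoxybenzyl)oxy]propanal
Product: 16 rac-5-[(4-methoxybenzyl)oxy]-1-(trimethylsilyl)pent-1-yn-3-ol, via lithium trimethylsilylacetylide 15 (not isolated)
Conditions: n-BuLi, THF, −78 °C; then 13, −78 °C
Reagents that add atoms: none
Why: 1,2-Addition of the lithium acetylide to the aldehyde builds the C7–C11 bond of the future propargylic centre, racemic at this stage.

Step 9
Reactants: 16 racemic propargylic alcohol
Product: 17 5-[(4-methoxybenzyl)oxy]-1-(trimethylsilyl)pent-1-yn-3-one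
Conditions: MnO2, CH2Cl2, rt
Reagents that add atoms: none
Why: Propargylic alcohols are oxidised by MnO2 under neutral conditions, which avoids β-elimination of the PMB-oxy group from the ynone.

Step 10
Reactants: 17 ynone
Product: 18 (R)-5-[(4-methoxybenzyl)oxy]-1-(trimethylsilyl)pent-1-yn-3-ol
Conditions: Ru[(R,R)-TsNCHPhCHPhNH](p-cymene) (cat.), i-PrOH, rt
Reagents that add atoms: none
Why: Noyori asymmetric transfer hydrogenation of an alkynyl ketone, in which the (R,R)-diamine ruthenium hydride recognises the alkynyl group and should deliver hydrogen to the face that gives the R alcohol.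

Step 11
Reactants: 18 (R)-propargylic alcohol
Product: 19 (R)-5-[(4-methoxybenzyl)oxy]-1-(trimethylsilyl)pent-1-yn-3-yl methanesulfonate
Conditions: MsCl, Et3N, CH2Cl2, −78 → 0 °C
Reagents that add atoms: methanesulfonyl chloride, CS(=O)(=O)Cl
Why: Mesylation with retention gives the leaving group needed for SN2' oxidative addition.

Step 12
Reactants: 11 enal; 19 (R)-propargylic mesylate
Product: 21 methyl (2R,4E,6R,7S)-2-(tert-butyldimethylsilyloxy)-6-hydroxy-7-{2-[(4-methoxybenzyl)oxy]ethyl}-4-methyl-9-(trimethylsilyl)non-4-en-8-ynoate, via allenylindium species 20 (not isolated)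
Conditions: PdCl2(dppf) (5 mol%), InI, THF/HMPA (3:1), rt
Reagents that add atoms: none
Why: Marshall propargylation, in which zerovalent palladium displaces the mesylate in an anti SN2' sense, transmetalation with InI gives the (P)-allenyl species of trivalent indium, and its cyclic SE2' addition to the enal should give the anti homopropargylic alcohol, C7 (S) coming from the mesylate with net inversion and C6 (R) from the transition state that keeps the alkenyl residue away from the C8 chain.

Step 13
Reactants: 21 anti homopropargylic alcohol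
Product: 22 methyl (2R,4E,6R,7S)-2-(tert-butyldimethylsilyloxy)-7-{2-[(4-methoxybenzyl)oxy]ethyl}-4-methyl-6-(triethylsilyloxy)-9-(trimethylsilyl)non-4-en-8-ynoate
Conditions: Et3SiOTf, 2,6-lutidine, CH2Cl2, −78 °C
Reagents that add atoms: triethylsilyl trifluoromethanesulfonate, CC[Si](CC)(CC)OS(=O)(=O)C(F)(F)F
Why: Silyl triflate silylation of the hindered C6 alcohol, with TES chosen because it can later be removed in the presence of both TBS ethers.

Step 14
Reactants: 22 TES ether ester
Product: 23 (2R,4E,6R,7S)-2-(tert-butyldimethylsilyloxy)-7-{2-[(4-methoxybenzyl)oxy]ethyl}-4-methyl-6-(triethylsilyloxy)-9-(trimethylsilyl)non-4-en-8-ynal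
Conditions: i-Bu2AlH, CH2Cl2, −78 °C
Reagents that add atoms: none
Why: Reduction of an α-silyloxy methyl ester with i-Bu2AlH at −78 °C stops at the aldehyde because the chelated tetrahedral aluminate survives until work-up.

Step 15
Reactants: 23 C1 aldehyde; 24 ethyltriphenylphosphonium bromide
Product: 28 (3S,4R,5E,8R,9Z)-8-(tert-butyldimethylsilyloxy)-10-iodo-1-[(4-methoxybenzyl)oxy]-6-methyl-4-(triethylsilyloxy)-3-[(trimethylsilyl)ethynyl]undeca-5,9-diene, via ethylidenetriphenylphosphorane 25 (not isolated), via (1-iodoethyl)triphenylphosphonium iodide 26 (not isolated), via (1-iodoethylidene)triphenylphosphorane 27 (not isolated)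
Conditions: 24, n-BuLi, THF, rt; I2, −78 °C; NaN(SiMe3)2, −20 °C; then 23, −78 °C
Reagents that add atoms: iodine, II
Why: Stork–Zhao olefination, in which the α-iodo ylide reacts with the aldehyde under kinetic Wittig control to give the Z 2-iodoalkene (iodine cis to C2), fixing the 1(10)-Z geometry, while the low temperature should preserve C2.

Step 16
Reactants: 28 alkenyl iodide PMB ether
Product: 29 (3S,4R,5E,8R,9Z)-8-(tert-butyldimethylsilyloxy)-10-iodo-6-methyl-4-(triethylsilyloxy)-3-[(trimethylsilyl)ethynyl]undeca-5,9-dien-1-ol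
Conditions: DDQ, CH2Cl2/pH 7 buffer, 0 °C
Reagents that add atoms: none
Why: Oxidative cleavage of the PMB ether by DDQ in buffered wet CH2Cl2 frees the primary C9 alcohol without affecting the silyl ethers, the alkenyl iodide or the silylalkyne.

Step 17
Reactants: 29 primary alcohol
Product: 30 (3S,4R,5E,8R,9Z)-8-(tert-butyldimethylsilyloxy)-10-iodo-6-methyl-4-(triethylsilyloxy)-3-[(trimethylsilyl)ethynyl]undeca-5,9-dienal
Conditions: Dess–Martin periodinane, CH2Cl2, 0 °C → rt
Reagents that add atoms: none
Why: Dess–Martin oxidation gives the C9 aldehyde under mild conditions, and this aldehyde has neither an α stereocentre nor a β leaving group.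

Step 18
Reactants: 30 iodo aldehyde
Product: 32 (1S,2Z,4R,6E,8R,9S)-4-(tert-butyldimethylsilyloxy)-2,6-dimethyl-8-(triethylsilyloxy)-9-[(trimethylsilyl)ethynyl]cyclodeca-2,6-dien-1-ol, via alkenylchromium dichloride 31 (not isolated)
Conditions: CrCl2 (excess), NiCl2 (cat.), DMSO/THF, rt, high dilution, slow addition
Reagents that add atoms: none
Why: Nozaki–Hiyama–Kishi reaction, in which nickel-catalysed formation of the alkenylchromium (divalent chromium as reductant, olefin geometry retained) and its chemoselective addition to the aldehyde close the ten-membered ring at C9–C10, C9 being set by substrate control (attack on the aldehyde face turned outward from the folding chain, carbonyl anti to the C10 methyl), which is expected to give 9S and must be verified.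

Step 19
Reactants: 32 silylalkyne ring alcohol
Product: 33 (1S,2Z,4R,6E,8R,9S)-4-(tert-butyldimethylsilyloxy)-9-ethynyl-2,6-dimethyl-8-(triethylsilyloxy)cyclodeca-2,6-dien-1-ol
Conditions: K2CO3, MeOH, rt
Reagents that add atoms: none
Why: Carbonate-catalysed methanolysis cleaves the C(sp)–Si bond selectively, while the O-silyl ethers of secondary alcohols should survive the short exposure.

Step 20
Reactants: 34 (E)-crotonaldehyde
Product: 35 (Z)-2-iodobut-2-enal
Conditions: I2, K2CO3, DMAP (cat.), THF/H2O, rt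
Reagents that add atoms: iodine, II
Why: α-Iodination of an enal by a Baylis–Hillman-type sequence (DMAP addition, iodination of the enolate, elimination of DMAP) should give the thermodynamically preferred Z iodoenal with methyl and iodine cis.

Step 21
Reactants: 35 (Z)-2-iodobut-2-enal
Product: 36 (Z)-2-iodobut-2-en-1-ol
Conditions: NaBH4, MeOH, 0 °C
Reagents that add atoms: none
Why: Borohydride 1,2-reduction of the aldehyde leaves the alkenyl iodide and its geometry untouched.

Step 22
Reactants: 36 (Z)-2-iodobut-2-en-1-ol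
Product: 37 (Z)-tert-butyl[(2-iodobut-2-en-1-yl)oxy]dimethylsilane
Conditions: TBSCl, imidazole, DMF, rt
Reagents that add atoms: tert-butyldimethylsilyl chloride, CC(C)(C)[Si](C)(C)Cl
Why: Standard silylation of a primary alcohol.

Step 23
Reactants: 37 alkenyl iodide TBS ether
Product: 39 (Z)-2-{[(tert-butyldimethylsilyl)oxy]methyl}but-2-enoic acid, via alkenyllithium 38 (not isolated)
Conditions: t-BuLi (2 equiv), Et2O, −78 °C; then CO2; then aq. HCl
Reagents that add atoms: carbon dioxide, O=C=O
Why: Iodine–lithium exchange of an alkenyl iodide proceeds with retention, and carboxylation at −78 °C (cold enough to suppress silyl migration) puts the carboxyl cis to the methyl group, which is the Z acid of the side chain.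

Step 24
Reactants: 33 ring alcohol; 39 side-chain acid
Product: 41 (1S,2Z,4R,6E,8R,9S)-4-(tert-butyldimethylsilyloxy)-9-ethynyl-2,6-dimethyl-8-(triethylsilyloxy)cyclodeca-2,6-dien-1-yl (Z)-2-{[(tert-butyldimethylsilyl)oxy]methyl}but-2-enoate, via mixed trichlorobenzoic anhydride 40 (not isolated)
Conditions: 2,4,6-Cl3C6H2COCl, Et3N, THF, rt; then 33, DMAP, toluene, rt
Reagents that add atoms: none
Why: Yamaguchi esterification, in which the mixed 2,4,6-trichlorobenzoic anhydride acylates the hindered allylic C9 alcohol with retention at C9, and brief contact with DMAP at room temperature is intended to keep the Z enoate from isomerising.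

Step 25
Reactants: 41 TES-protected ester
Product: 42 (1S,2Z,4R,6E,8R,9S)-4-(tert-butyldimethylsilyloxy)-9-ethynyl-8-hydroxy-2,6-dimethylcyclodeca-2,6-dien-1-yl (Z)-2-{[(tert-butyldimethylsilyl)oxy]methyl}but-2-enoate
Conditions: PPTS, MeOH/CH2Cl2, 0 °C
Reagents that add atoms: none
Why: Mild acid methanolysis removes the TES ether much faster than the TBS ethers, uncovering the C6 hydroxyl next to the ethynyl group, and any concurrent loss of the primary TBS ether would be made good in step 27.

Step 26
Reactants: 42 trans-6-hydroxy-7-ethynyl dienol ester; 43 carbon monoxide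
Product: 44 bis-TBS ether of the target, (2R,6R,7S,9S)-2-(tert-butyldimethylsilyloxy)-9-[(Z)-2-{[(tert-butyldimethylsilyl)oxy]methyl}but-2-enoyloxy]germacra-1(10)Z,4E,11(13)-trien-12,6-olide
Conditions: PdCl2 (10 mol%), PPh3 (20 mol%), SnCl2 (10 mol%), CO (7 bar), MeCN, 70 °C
Reagents that add atoms: none
Why: The C6 hydroxyl and CO form an alkoxycarbonyl complex of divalent palladium, which adds syn across the tethered C11≡C13 triple bond, and protonolysis of the alkenyl–palladium bond by the HCl released in the first stage frees the exo-methylene lactone and returns the catalyst. The closest known reaction type is the palladium-catalysed cyclocarbonylation of homopropargylic alcohols (2-ethynylcycloalkanols) to α-methylene-γ-butyrolactones. The one new ring, the γ-lactone, closes by intramolecular acylpalladation in the 5-exo-dig mode, forming O–C12 and C12–C11. No stereocentre is created, and the trans ring fusion is inherited from the anti C6/C7 pair made in step 12. The step needs selectivity for the alkyne over the two ring alkenes and the enoate and for exo closure, and both follow from the tether, since only the C6-bound alkoxycarbonyl–palladium unit can reach C11 through a five-membered transition state; no base is present that could isomerise the Z enoate or cleave the C9 ester.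

Step 27
Reactants: 44 bis-TBS lactone
Product: 45 CNP0273961.1, (2R,6R,7S,9S)-2-hydroxy-9-[(Z)-2-(hydroxymethyl)but-2-enoyloxy]germacra-1(10)Z,4E,11(13)-trien-12,6-olide
Conditions: HF·pyridine, pyridine, THF, 0 °C → rt
Reagents that add atoms: none
Why: Buffered fluoride cleavage removes the secondary and the primary TBS ether under conditions that the α-methylene lactone, the allylic ester and the Z enoate tolerate.

**Compound list**

1 | prenyl acetate | CC(C)=CCOC(C)=O | starting material
2 | (E)-4-hydroxy-3-methylbut-2-en-1-yl acetate | CC(=O)OC/C=C(\C)CO | intermediate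
3 | (E)-4-iodo-3-methylbut-2-en-1-yl acetate | CC(=O)OC/C=C(\C)CI | intermediate
4 | 2-[(tert-butyldimethylsilyl)oxy]acetic acid | CC(C)(C)[Si](C)(C)OCC(=O)O | starting material
5 | (S)-4-benzyloxazolidin-2-one | O=C1N[C@@H](Cc2ccccc2)CO1 | starting material
6 | 2-[(tert-butyldimethylsilyl)oxy]acetic pivalic anhydride | CC(C)(C)[Si](C)(C)OCC(=O)OC(=O)C(C)(C)C | intermediate
7 | (S)-4-benzyl-3-{2-[(tert-butyldimethylsilyl)oxy]acetyl}oxazolidin-2-one | CC(C)(C)[Si](C)(C)OCC(=O)N1[C@@H](Cc2ccccc2)COC1=O | intermediate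
8 | sodium Z-enolate of 7 | [Na+].[O-]/C(=C\O[Si](C)(C)C(C)(C)C)N1[C@@H](Cc2ccccc2)COC1=O | intermediate
9 | (S)-4-benzyl-3-[(2R,4E)-6-acetoxy-2-(tert-butyldimethylsilyloxy)-4-methylhex-4-enoyl]oxazolidin-2-one | CC(=O)OC/C=C(\C)C[C@@H](O[Si](C)(C)C(C)(C)C)C(=O)N1[C@@H](Cc2ccccc2)COC1=O | intermediate
10 | methyl (2R,4E)-2-(tert-butyldimethylsilyloxy)-6-hydroxy-4-methylhex-4-enoate | COC(=O)[C@H](O[Si](C)(C)C(C)(C)C)C/C(C)=C/CO | intermediate
11 | methyl (2R,4E)-2-(tert-butyldimethylsilyloxy)-4-methyl-6-oxohex-4-enoate | COC(=O)[C@H](O[Si](C)(C)C(C)(C)C)C/C(C)=C/C=O | intermediate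
12 | 3-[(4-methoxybenzyl)oxy]propan-1-ol | COc1ccc(COCCCO)cc1 | starting material
13 | 3-[(4-methoxybenzyl)oxy]propanal | COc1ccc(COCCC=O)cc1 | intermediate
14 | trimethylsilylacetylene | C#C[Si](C)(C)C | starting material
15 | lithium (trimethylsilyl)acetylide | [Li]C#C[Si](C)(C)C | intermediate
16 | rac-5-[(4-methoxybenzyl)oxy]-1-(trimethylsilyl)pent-1-yn-3-ol | COc1ccc(COCCC(O)C#C[Si](C)(C)C)cc1 | intermediate
17 | 5-[(4-methoxybenzyl)oxy]-1-(trimethylsilyl)pent-1-yn-3-one | COc1ccc(COCCC(=O)C#C[Si](C)(C)C)cc1 | intermediate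
18 | (R)-5-[(4-methoxybenzyl)oxy]-1-(trimethylsilyl)pent-1-yn-3-ol | COc1ccc(COCC[C@@H](O)C#C[Si](C)(C)C)cc1 | intermediate
19 | (R)-5-[(4-methoxybenzyl)oxy]-1-(trimethylsilyl)pent-1-yn-3-yl methanesulfonate | COc1ccc(COCC[C@@H](OS(C)(=O)=O)C#C[Si](C)(C)C)cc1 | intermediate
20 | (P)-{5-[(4-methoxybenzyl)oxy]-1-(trimethylsilyl)penta-1,2-dien-1-yl}indium iodide methanesulfonate (allene axis P, not expressible in the SMILES) | COc1ccc(COCCC=C=C([In](I)OS(C)(=O)=O)[Si](C)(C)C)cc1 | intermediate
21 | methyl (2R,4E,6R,7S)-2-(tert-butyldimethylsilyloxy)-6-hydroxy-7-{2-[(4-methoxybenzyl)oxy]ethyl}-4-methyl-9-(trimethylsilyl)non-4-en-8-ynoate | COC(=O)[C@H](O[Si](C)(C)C(C)(C)C)C/C(C)=C/[C@@H](O)[C@@H](CCOCc1ccc(OC)cc1)C#C[Si](C)(C)C | intermediate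
22 | methyl (2R,4E,6R,7S)-2-(tert-butyldimethylsilyloxy)-7-{2-[(4-methoxybenzyl)oxy]ethyl}-4-methyl-6-(triethylsilyloxy)-9-(trimethylsilyl)non-4-en-8-ynoate | COC(=O)[C@H](O[Si](C)(C)C(C)(C)C)C/C(C)=C/[C@@H](O[Si](CC)(CC)CC)[C@@H](CCOCc1ccc(OC)cc1)C#C[Si](C)(C)C | intermediate
23 | (2R,4E,6R,7S)-2-(tert-butyldimethylsilyloxy)-7-{2-[(4-methoxybenzyl)oxy]ethyl}-4-methyl-6-(triethylsilyloxy)-9-(trimethylsilyl)non-4-en-8-ynal | O=C[C@H](O[Si](C)(C)C(C)(C)C)C/C(C)=C/[C@@H](O[Si](CC)(CC)CC)[C@@H](CCOCc1ccc(OC)cc1)C#C[Si](C)(C)C | intermediate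
24 | ethyltriphenylphosphonium bromide | CC[P+](c1ccccc1)(c1ccccc1)c1ccccc1.[Br-] | starting material
25 | ethylidenetriphenylphosphorane | CC=P(c1ccccc1)(c1ccccc1)c1ccccc1 | intermediate
26 | (1-iodoethyl)triphenylphosphonium iodide | CC(I)[P+](c1ccccc1)(c1ccccc1)c1ccccc1.[I-] | intermediate
27 | (1-iodoethylidene)triphenylphosphorane | CC(I)=P(c1ccccc1)(c1ccccc1)c1ccccc1 | intermediate
28 | (3S,4R,5E,8R,9Z)-8-(tert-butyldimethylsilyloxy)-10-iodo-1-[(4-methoxybenzyl)oxy]-6-methyl-4-(triethylsilyloxy)-3-[(trimethylsilyl)ethynyl]undeca-5,9-diene | C/C(I)=C/[C@H](O[Si](C)(C)C(C)(C)C)C/C(C)=C/[C@@H](O[Si](CC)(CC)CC)[C@@H](CCOCc1ccc(OC)cc1)C#C[Si](C)(C)C | intermediate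
29 | (3S,4R,5E,8R,9Z)-8-(tert-butyldimethylsilyloxy)-10-iodo-6-methyl-4-(triethylsilyloxy)-3-[(trimethylsilyl)ethynyl]undeca-5,9-dien-1-ol | C/C(I)=C/[C@H](O[Si](C)(C)C(C)(C)C)C/C(C)=C/[C@@H](O[Si](CC)(CC)CC)[C@@H](CCO)C#C[Si](C)(C)C | intermediate
30 | (3S,4R,5E,8R,9Z)-8-(tert-butyldimethylsilyloxy)-10-iodo-6-methyl-4-(triethylsilyloxy)-3-[(trimethylsilyl)ethynyl]undeca-5,9-dienal | C/C(I)=C/[C@H](O[Si](C)(C)C(C)(C)C)C/C(C)=C/[C@@H](O[Si](CC)(CC)CC)[C@@H](CC=O)C#C[Si](C)(C)C | intermediate
31 | alkenylchromium dichloride derived from 30 (CrCl2 unit in place of iodine, geometry retained) | C/C([Cr](Cl)Cl)=C/[C@H](O[Si](C)(C)C(C)(C)C)C/C(C)=C/[C@@H](O[Si](CC)(CC)CC)[C@@H](CC=O)C#C[Si](C)(C)C | intermediate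
32 | (1S,2Z,4R,6E,8R,9S)-4-(tert-butyldimethylsilyloxy)-2,6-dimethyl-8-(triethylsilyloxy)-9-[(trimethylsilyl)ethynyl]cyclodeca-2,6-dien-1-ol | CC[Si](CC)(CC)O[C@@H]1/C=C(\C)C[C@@H](O[Si](C)(C)C(C)(C)C)/C=C(/C)[C@@H](O)C[C@H]1C#C[Si](C)(C)C | intermediate
33 | (1S,2Z,4R,6E,8R,9S)-4-(tert-butyldimethylsilyloxy)-9-ethynyl-2,6-dimethyl-8-(triethylsilyloxy)cyclodeca-2,6-dien-1-ol | CC[Si](CC)(CC)O[C@@H]1/C=C(\C)C[C@@H](O[Si](C)(C)C(C)(C)C)/C=C(/C)[C@@H](O)C[C@H]1C#C | intermediate
34 | (E)-crotonaldehyde | C/C=C/C=O | starting material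
35 | (Z)-2-iodobut-2-enal | C/C=C(\I)C=O | intermediate
36 | (Z)-2-iodobut-2-en-1-ol | C/C=C(\I)CO | intermediate
37 | (Z)-tert-butyl[(2-iodobut-2-en-1-yl)oxy]dimethylsilane | C/C=C(\I)CO[Si](C)(C)C(C)(C)C | intermediate
38 | (E)-1-[(tert-butyldimethylsilyl)oxy]but-2-en-2-yllithium (geometry of 37 retained) | C/C=C(\[Li])CO[Si](C)(C)C(C)(C)C | intermediate
39 | (Z)-2-{[(tert-butyldimethylsilyl)oxy]methyl}but-2-enoic acid | C/C=C(\C(=O)O)CO[Si](C)(C)C(C)(C)C | intermediate
40 | mixed anhydride of 39 and 2,4,6-trichlorobenzoic acid | C/C=C(\C(=O)OC(=O)c1c(Cl)cc(Cl)cc1Cl)CO[Si](C)(C)C(C)(C)C | intermediate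
41 | (1S,2Z,4R,6E,8R,9S)-4-(tert-butyldimethylsilyloxy)-9-ethynyl-2,6-dimethyl-8-(triethylsilyloxy)cyclodeca-2,6-dien-1-yl (Z)-2-{[(tert-butyldimethylsilyl)oxy]methyl}but-2-enoate | CC[Si](CC)(CC)O[C@@H]1/C=C(\C)C[C@@H](O[Si](C)(C)C(C)(C)C)/C=C(/C)[C@@H](OC(=O)/C(=C\C)CO[Si](C)(C)C(C)(C)C)C[C@H]1C#C | intermediate
42 | (1S,2Z,4R,6E,8R,9S)-4-(tert-butyldimethylsilyloxy)-9-ethynyl-8-hydroxy-2,6-dimethylcyclodeca-2,6-dien-1-yl (Z)-2-{[(tert-butyldimethylsilyl)oxy]methyl}but-2-enoate | O[C@@H]1/C=C(\C)C[C@@H](O[Si](C)(C)C(C)(C)C)/C=C(/C)[C@@H](OC(=O)/C(=C\C)CO[Si](C)(C)C(C)(C)C)C[C@H]1C#C | intermediate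
43 | carbon monoxide | [C-]#[O+] | starting material
44 | bis-TBS ether of the target, (2R,6R,7S,9S)-2-(tert-butyldimethylsilyloxy)-9-[(Z)-2-{[(tert-butyldimethylsilyl)oxy]methyl}but-2-enoyloxy]germacra-1(10)Z,4E,11(13)-trien-12,6-olide | C=C1C(=O)O[C@@H]2/C=C(\C)C[C@@H](O[Si](C)(C)C(C)(C)C)/C=C(/C)[C@@H](OC(=O)/C(=C\C)CO[Si](C)(C)C(C)(C)C)C[C@@H]12 | intermediate
45 | CNP0273961.1, (2R,6R,7S,9S)-2-hydroxy-9-[(Z)-2-(hydroxymethyl)but-2-enoyloxy]germacra-1(10)Z,4E,11(13)-trien-12,6-olide | C=C1C(=O)O[C@@H]2/C=C(\C)C[C@@H](O)/C=C(/C)[C@@H](OC(=O)/C(=C\C)CO)C[C@@H]12 | target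

**Step count**

Total: 27 steps. Longest linear sequence: 17 steps (1, 2, 4–6, 12–19, 24–27, from prenyl acetate). Side branches: step 3 (imide), steps 7–11 (mesylate), steps 20–23 (side-chain acid).

**Steps most likely to fail**

Step 18. The ring closure has to overcome transannular strain, and the alkenylchromium may attack either aldehyde face, so poor or reversed facial selectivity at C9 is the main concern. The fallback replaces substrate control by reagent control. It sets out from 32 as obtained (C9 epimers). Oxidation with Dess–Martin periodinane in CH2Cl2 gives the cyclodecadienone F1. Reduction of this ketone with catecholborane and (R)-2-methyl-CBS-oxazaborolidine in toluene at −78 °C, with the alkenyl residue acting as the large group, should give the 9S alcohol and so comes back to the route at 32.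

Step 26. The chloride-rich, Lewis-acidic medium at 70 °C may ionise the allylic C6 alcohol or strip silyl ethers before carbonylation, or the acylpalladation may stall on the crowded ring. The fallback forms the same lactone by a radical instead of a palladium pathway and sets out from 42. Acylation of the C6 hydroxyl with Se-phenyl carbonochloridoselenoate (PhSeCOCl) and pyridine in CH2Cl2 at 0 °C gives the Se-phenyl selenocarbonate F2. Treatment with Bu3SnH and AIBN in benzene at 80 °C generates the alkoxycarbonyl radical, which cyclises 5-exo-dig onto the alkyne; hydrogen transfer to the alkenyl radical gives the exo-methylene lactone, and the sequence comes back to the route at 44.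

Step 24. Activation of the Z acid in the presence of DMAP may isomerise the enoate by reversible conjugate addition, and acylation of the hindered ring alcohol may be slow. The fallback avoids acyl activation altogether and sets out from 33. Dess–Martin oxidation gives the ethynyl cyclodecadienone F3. Reduction with catecholborane and (S)-2-methyl-CBS-oxazaborolidine should give the 9R alcohol F4. Mitsunobu esterification of this alcohol with acid 39 (PPh3, diisopropyl azodicarboxylate, THF, 0 °C) uses the carboxylate as nucleophile, inverts C9 and comes back to the route at 41.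

**Further compounds**

F1 | step 18 | (2Z,4R,6E,8R,9S)-4-(tert-butyldimethylsilyloxy)-2,6-dimethyl-8-(triethylsilyloxy)-9-[(trimethylsilyl)ethynyl]cyclodeca-2,6-dien-1-one | CC[Si](CC)(CC)O[C@@H]1/C=C(\C)C[C@@H](O[Si](C)(C)C(C)(C)C)/C=C(/C)C(=O)C[C@H]1C#C[Si](C)(C)C
F2 | step 26 | Se-phenyl selenocarbonate of 42 at the C6 oxygen (all stereocentres and olefin geometries as in 42) | O=C([Se]c1ccccc1)O[C@@H]1/C=C(\C)C[C@@H](O[Si](C)(C)C(C)(C)C)/C=C(/C)[C@@H](OC(=O)/C(=C\C)CO[Si](C)(C)C(C)(C)C)C[C@H]1C#C
F3 | step 24 | (2Z,4R,6E,8R,9S)-4-(tert-butyldimethylsilyloxy)-9-ethynyl-2,6-dimethyl-8-(triethylsilyloxy)cyclodeca-2,6-dien-1-one | CC[Si](CC)(CC)O[C@@H]1/C=C(\C)C[C@@H](O[Si](C)(C)C(C)(C)C)/C=C(/C)C(=O)C[C@H]1C#C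
F4 | step 24 | (1R,2Z,4R,6E,8R,9S)-4-(tert-butyldimethylsilyloxy)-9-ethynyl-2,6-dimethyl-8-(triethylsilyloxy)cyclodeca-2,6-dien-1-ol (C9 epimer of 33) | CC[Si](CC)(CC)O[C@@H]1/C=C(\C)C[C@@H](O[Si](C)(C)C(C)(C)C)/C=C(/C)[C@H](O)C[C@H]1C#C
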